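**Retrosynthetic overview**

1. The three esters go on last: Yamaguchi acylation of C5–OH after axial allylic hydroxylation of C5, acylation of C6–OH, and C6–OH-directed epoxidation of the isopropenyl group, all on a trans-hydrindanone alcohol.
2. The six-membered ring is formed second, by a photochemical C6–C7 bond formation: ring-closing allylic C–H carbonyl allylation of a 2-methylprop-1-enyl group onto a tethered aldehyde, which also creates the isopropenyl group and the trans C6/C7 centres.
3. That aldehyde comes from a fully substituted cyclopentanone: three-component coupling (vinyl-copper addition, acetaldehyde aldol, acetylation) on a 4-substituted cyclopentenone, then formaldehyde-ene homologation of the carvone isopropenyl group (it becomes C4=CH2 and C5).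
4. The five-membered ring is made first, from (S)-carvone: epoxidation, acyl-shift ring contraction, deacetylative diazo transfer and 1,2-hydride shift give (R)-4-isopropenylcyclopent-2-enone.
5. Side chains: (R)-2-methylbutanoic acid is bought; (2E,4S)-4-acetoxy-3-methylpent-2-enoic acid is made in three steps from L-lactic-acid-derived (S)-2-acetoxypropanoyl chloride.

Assumption: (S)-carvone, (R)-2-methylbutanoic acid and (S)-2-acetoxypropanoyl chloride are bought as single enantiomers; bicyclic compounds use octahydro-1H-inden-2-one locants (C1 acetoxyethyl, C2 ketone, C4 methylidene, C5/C6 oxygenated, C7 three-carbon unit).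

**Route**

Step 1
Reactants: 1 (S)-carvone; 2 hydrogen peroxide
Product: 3 trans-carvone oxide (1S,4S,6S)-1-methyl-4-(prop-1-en-2-yl)-7-oxabicyclo[4.1.0]heptan-2-one
Conditions: 30% aq. H2O2, NaOH (cat.), MeOH, 0 °C
Reagents that add atoms: hydrogen peroxide, OO
Why: Weitz–Scheffer nucleophilic epoxidation attacks only the electron-poor enone alkene, and hydroperoxide adds to the ring face anti to the isopropenyl group, so the epoxide forms trans to it and the isopropenyl alkene is untouched.

Step 2
Reactants: 3 trans-carvone oxide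
Product: 4 (4S)-2-acetyl-4-(prop-1-en-2-yl)cyclopentan-1-one (C2 epimers and enol form)
Conditions: BF3·OEt2 (0.3 equiv), CH2Cl2, −20 → 0 °C
Reagents that add atoms: none
Why: Lewis-acid epoxy-ketone rearrangement (1,2-acyl shift of the House–Meinwald type): ionisation of the secondary C–O bond is followed by migration of the ring acyl carbon, which contracts the ring to the 2-acetylcyclopentanone and leaves the isopropenyl-bearing centre untouched (the new C2 centre is enolisable and inconsequential).

Step 3
Reactants: 4 (4S)-2-acetyl-4-(prop-1-en-2-yl)cyclopentan-1-one; 5 4-acetamidobenzenesulfonyl azide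
Product: 6 (4S)-2-diazo-4-(prop-1-en-2-yl)cyclopentan-1-one
Conditions: DBU, MeCN, 0 °C → rt
Reagents that add atoms: 4-acetamidobenzenesulfonyl azide, CC(=O)Nc1ccc(cc1)S(=O)(=O)N=[N+]=[N-]
Why: Regitz deacylative diazo transfer: the diketone enolate adds to the sulfonyl azide and the less hindered acetyl group leaves as the N-acetylsulfonamide, so the diazo group sits regiospecifically on the carbon between the former carbonyls.

Step 4
Reactants: 6 (4S)-2-diazo-4-(prop-1-en-2-yl)cyclopentan-1-one
Product: 7 (4R)-4-(prop-1-en-2-yl)cyclopent-2-en-1-one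
Conditions: Rh2(OAc)4 (1 mol%), CH2Cl2, rt
Reagents that add atoms: none
Why: Rhodium-carbene 1,2-hydride shift from the only adjacent CH2 gives the enone with the alkene regiospecifically next to the stereocentre, under neutral conditions that neither racemise nor conjugate it.

Step 5
Reactants: 7 (4R)-4-(prop-1-en-2-yl)cyclopent-2-en-1-one; 8 2-methylprop-1-en-1-ylmagnesium bromide; 9 acetaldehyde; 10 acetic anhydride
Product: 13 (1S)-1-[(1S,2S,3R)-2-(2-methylprop-1-en-1-yl)-5-oxo-3-(prop-1-en-2-yl)cyclopentyl]ethyl acetate, via magnesium enolate 11 (not isolated), via magnesium aldolate 12 (not isolated)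
Conditions: CuBr·SMe2 (10 mol%), THF, −78 °C; then CH3CHO, −78 °C; then Ac2O, −78 → 0 °C
Reagents that add atoms: 2-methylprop-1-en-1-ylmagnesium bromide, CC(C)=C[Mg]Br; acetaldehyde, CC=O; acetic anhydride, CC(=O)OC(C)=O
Why: Three-component coupling: copper-catalysed conjugate addition enters trans to the C4 isopropenyl group, the magnesium enolate then adds to acetaldehyde through a chelated Zimmerman–Traxler chair from the face opposite the new substituent to give the anti aldolate (ring C1 and the carbinol centre), and acetic anhydride traps it as the acetate.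

Step 6
Reactants: 13 cyclopentanone acetate; 14 formaldehyde (as paraformaldehyde)
Product: 15 (1S)-1-[(1S,2S,3R)-3-(4-hydroxybut-1-en-2-yl)-2-(2-methylprop-1-en-1-yl)-5-oxocyclopentyl]ethyl acetate
Conditions: (CH2O)n, Me2AlCl (2 equiv), CH2Cl2, −78 → 0 °C; then 1 M HCl
Reagents that add atoms: formaldehyde, C=O
Why: Lewis-acid carbonyl-ene reaction of formaldehyde, fastest at the unhindered 1,1-disubstituted alkene with hydrogen taken from its methyl group, homologates the isopropenyl group to a 4-hydroxybut-1-en-2-yl group without touching a stereocentre.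

Step 7
Reactants: 15 homoallylic alcohol
Product: 16 (1S)-1-[(1S,2S,3R)-2-(2-methylprop-1-en-1-yl)-5-oxo-3-(4-oxobut-1-en-2-yl)cyclopentyl]ethyl acetate
Conditions: Dess–Martin periodinane, pyridine, CH2Cl2, 0 °C
Reagents that add atoms: none
Why: Dess–Martin oxidation of the primary alcohol under buffered, non-enolising conditions gives the β,γ-unsaturated aldehyde without moving the alkene into conjugation.

Step 8
Reactants: 16 keto aldehyde
Product: 17 (1S)-1-[(1S,3aR,6S,7R,7aR)-6-hydroxy-4-methylidene-2-oxo-7-(prop-1-en-2-yl)octahydro-1H-inden-1-yl]ethyl acetate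
Conditions: 9-mesityl-10-methylacridinium perchlorate (5 mol%), CrCl2 (10 mol%), CH2Cl2, 450 nm LEDs, rt
Reagents that add atoms: none
Why: Proposed new method: the excited acridinium oxidises the electron-rich trisubstituted alkene to its radical cation, loss of a methyl proton gives a 2-substituted allyl radical that CrCl2 captures at its CH2 end, and the resulting allylchromium (trivalent chromium) adds through its γ-carbon to the tethered aldehyde in a chair-like six-membered transition state fused trans-decalin-like to the forming ring, so the new C6–OH and the newly unveiled C7 isopropenyl group end up trans-diequatorial on the existing trans ring fusion before protonolysis and reduction of trivalent back to divalent chromium close the redox-neutral cycle; the closest known reaction types are the intermolecular acridinium/chromium allylation of aldehydes with simple alkenes through allylic C–H activation and the thermal carbonyl-ene cyclisation of citronellal to isopulegol, and the ring-closing use on a 2-methylprop-1-enyl/aldehyde pair is new.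

Step 9
Reactants: 17 hydrindanone alcohol; 18 tert-butyl hydroperoxide
Product: 19 (1S)-1-[(1S,3aR,6S,7S,7aR)-6-hydroxy-4-methylidene-7-[(2S)-2-methyloxiran-2-yl]-2-oxooctahydro-1H-inden-1-yl]ethyl acetate
Conditions: VO(acac)2 (5 mol%), t-BuOOH (decane), CH2Cl2, 0 °C → rt
Reagents that add atoms: tert-butyl hydroperoxide, CC(C)(C)OO
Why: Hydroxyl-directed vanadium-catalysed epoxidation of a homoallylic alcohol: the vanadate ester of the equatorial C6–OH delivers the peroxide oxygen through a chair-like array to the face of the gauche C7 isopropenyl group turned toward C6, in the rotamer with =CH2 syn to H-7 and the methyl between C6 and C7a, which gives the (S) epoxide centre, while the C4 methylidene is out of reach because the C6–O bond is antiperiplanar to C5–C4.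

Step 10
Reactants: 19 epoxy alcohol; 20 (2R)-2-methylbutanoic acid
Product: 22 (1S,3aR,6S,7S,7aR)-1-[(1S)-1-(acetyloxy)ethyl]-4-methylidene-7-[(2S)-2-methyloxiran-2-yl]-2-oxooctahydro-1H-inden-6-yl (2R)-2-methylbutanoate, via O-acylisourea 21 (not isolated)
Conditions: DIC, DMAP (10 mol%), CH2Cl2, 0 °C → rt
Reagents that add atoms: (2R)-2-methylbutanoic acid, CC[C@@H](C)C(=O)O
Why: Steglich esterification of the only free hydroxyl with the bought acid under mild conditions that leave the epoxide, the β-acetoxy ketone and every stereocentre unchanged.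

Step 11
Reactants: 22 C6 ester; 18 tert-butyl hydroperoxide
Product: 23 (1S,3aR,5S,6R,7S,7aR)-1-[(1S)-1-(acetyloxy)ethyl]-5-hydroxy-4-methylidene-7-[(2S)-2-methyloxiran-2-yl]-2-oxooctahydro-1H-inden-6-yl (2R)-2-methylbutanoate
Conditions: SeO2 (30 mol%), t-BuOOH, CH2Cl2, rt
Reagents that add atoms: tert-butyl hydroperoxide, CC(C)(C)OO
Why: Selenium dioxide allylic hydroxylation (ene reaction then [2,3]-sigmatropic shift) on the only remaining alkene: the ene step removes the axial hydrogen of the C5 methylene in preference to the tertiary ring-fusion H-3a, and the sigmatropic shift returns oxygen to the same axial face, giving the (5S) alcohol cis to the C6 ester with the methylidene restored.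

Step 12
Reactants: 24 (2S)-2-(acetyloxy)propanoyl chloride; 25 methylmagnesium bromide
Product: 26 (2S)-3-oxobutan-2-yl acetate
Conditions: Fe(acac)3 (3 mol%), THF, −78 °C
Reagents that add atoms: methylmagnesium bromide, C[Mg]Br
Why: Iron-catalysed acyl chloride–Grignard cross-coupling at −78 °C stops at the methyl ketone and does not enolise the lactate-derived stereocentre.

Step 13
Reactants: 26 (2S)-3-oxobutan-2-yl acetate; 27 tert-butyl (triphenylphosphoranylidene)acetate
Product: 28 tert-butyl (2E,4S)-4-(acetyloxy)-3-methylpent-2-enoate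
Conditions: PhMe, 90 °C
Reagents that add atoms: tert-butyl (triphenylphosphoranylidene)acetate, CC(C)(C)OC(=O)C=P(c1ccccc1)(c1ccccc1)c1ccccc1
Why: Wittig olefination with a stabilised ylide puts the ester trans to the larger 1-acetoxyethyl group (E alkene) under base-free conditions that keep the α-acetoxy stereocentre intact.

Step 14
Reactants: 28 tert-butyl ester
Product: 29 (2E,4S)-4-(acetyloxy)-3-methylpent-2-enoic acid
Conditions: CF3CO2H, CH2Cl2, 0 °C → rt
Reagents that add atoms: none
Why: Acidolysis of the tert-butyl ester (E1 loss of 2-methylpropene) frees the acid without touching the secondary acetate or the alkene geometry.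

Step 15
Reactants: 23 C5 alcohol; 29 (2E,4S)-4-(acetyloxy)-3-methylpent-2-enoic acid
Product: 31 target CNP0170703.2, via mixed anhydride 30 (not isolated)
Conditions: 2,4,6-Cl3C6H2COCl, Et3N, THF, rt; then 23, DMAP, PhMe, 0 °C → rt
Reagents that add atoms: (2E,4S)-4-(acetyloxy)-3-methylpent-2-enoic acid, OC(=O)/C=C(\C)[C@H](C)OC(C)=O
Why: Yamaguchi esterification: the preformed mixed anhydride acylates the hindered axial allylic C5–OH quickly at low temperature (outrunning 1,2-acyl migration from C6) with retention at every centre, which completes the target.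

**Compound list**

1 | (S)-carvone, (5S)-2-methyl-5-(prop-1-en-2-yl)cyclohex-2-en-1-one | C=C(C)[C@@H]1CC(=O)C(C)=CC1 | starting material
2 | hydrogen peroxide | OO | starting material
3 | (1S,4S,6S)-1-methyl-4-(prop-1-en-2-yl)-7-oxabicyclo[4.1.0]heptan-2-one | C=C(C)[C@@H]1CC(=O)[C@@]2(C)O[C@H]2C1 | intermediate
4 | (4S)-2-acetyl-4-(prop-1-en-2-yl)cyclopentan-1-one (C2 epimers/enol) | C=C(C)[C@@H]1CC(=O)C(C(C)=O)C1 | intermediate
5 | 4-acetamidobenzenesulfonyl azide | CC(=O)Nc1ccc(cc1)S(=O)(=O)N=[N+]=[N-] | starting material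
6 | (4S)-2-diazo-4-(prop-1-en-2-yl)cyclopentan-1-one | C=C(C)[C@@H]1CC(=O)C(=[N+]=[N-])C1 | intermediate
7 | (4R)-4-(prop-1-en-2-yl)cyclopent-2-en-1-one | C=C(C)[C@@H]1CC(=O)C=C1 | intermediate
8 | 2-methylprop-1-en-1-ylmagnesium bromide | CC(C)=C[Mg]Br | starting material
9 | acetaldehyde | CC=O | starting material
10 | acetic anhydride | CC(=O)OC(C)=O | starting material
11 | bromomagnesium (3S,4R)-3-(2-methylprop-1-en-1-yl)-4-(prop-1-en-2-yl)cyclopent-1-en-1-olate | C=C(C)[C@@H]1CC(O[Mg]Br)=C[C@H]1C=C(C)C | intermediate
12 | bromomagnesium (1S)-1-[(1S,2S,3R)-2-(2-methylprop-1-en-1-yl)-5-oxo-3-(prop-1-en-2-yl)cyclopentyl]ethanolate | C=C(C)[C@@H]1CC(=O)[C@H]([C@H](C)O[Mg]Br)[C@H]1C=C(C)C | intermediate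
13 | (1S)-1-[(1S,2S,3R)-2-(2-methylprop-1-en-1-yl)-5-oxo-3-(prop-1-en-2-yl)cyclopentyl]ethyl acetate | C=C(C)[C@@H]1CC(=O)[C@H]([C@H](C)OC(C)=O)[C@H]1C=C(C)C | intermediate
14 | formaldehyde (used as paraformaldehyde) | C=O | starting material
15 | (1S)-1-[(1S,2S,3R)-3-(4-hydroxybut-1-en-2-yl)-2-(2-methylprop-1-en-1-yl)-5-oxocyclopentyl]ethyl acetate | C=C(CCO)[C@@H]1CC(=O)[C@H]([C@H](C)OC(C)=O)[C@H]1C=C(C)C | intermediate
16 | (1S)-1-[(1S,2S,3R)-2-(2-methylprop-1-en-1-yl)-5-oxo-3-(4-oxobut-1-en-2-yl)cyclopentyl]ethyl acetate | C=C(CC=O)[C@@H]1CC(=O)[C@H]([C@H](C)OC(C)=O)[C@H]1C=C(C)C | intermediate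
17 | (1S)-1-[(1S,3aR,6S,7R,7aR)-6-hydroxy-4-methylidene-2-oxo-7-(prop-1-en-2-yl)octahydro-1H-inden-1-yl]ethyl acetate | C=C1[C@@H]2CC(=O)[C@H]([C@H](C)OC(C)=O)[C@H]2[C@H](C(C)=C)[C@@H](O)C1 | intermediate
18 | tert-butyl hydroperoxide | CC(C)(C)OO | starting material
19 | (1S)-1-[(1S,3aR,6S,7S,7aR)-6-hydroxy-4-methylidene-7-[(2S)-2-methyloxiran-2-yl]-2-oxooctahydro-1H-inden-1-yl]ethyl acetate | C=C1[C@@H]2CC(=O)[C@H]([C@H](C)OC(C)=O)[C@H]2[C@H]([C@@]2(C)CO2)[C@@H](O)C1 | intermediate
20 | (2R)-2-methylbutanoic acid | CC[C@@H](C)C(=O)O | starting material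
21 | O-[(2R)-2-methylbutanoyl]-N,N'-diisopropylisourea | CC[C@@H](C)C(=O)OC(=NC(C)C)NC(C)C | intermediate
22 | (1S,3aR,6S,7S,7aR)-1-[(1S)-1-(acetyloxy)ethyl]-4-methylidene-7-[(2S)-2-methyloxiran-2-yl]-2-oxooctahydro-1H-inden-6-yl (2R)-2-methylbutanoate | C=C1[C@@H]2CC(=O)[C@H]([C@H](C)OC(C)=O)[C@H]2[C@H]([C@@]2(C)CO2)[C@@H](OC(=O)[C@H](C)CC)C1 | intermediate
23 | (1S,3aR,5S,6R,7S,7aR)-1-[(1S)-1-(acetyloxy)ethyl]-5-hydroxy-4-methylidene-7-[(2S)-2-methyloxiran-2-yl]-2-oxooctahydro-1H-inden-6-yl (2R)-2-methylbutanoate | C=C1[C@@H]2CC(=O)[C@H]([C@H](C)OC(C)=O)[C@H]2[C@H]([C@@]2(C)CO2)[C@@H](OC(=O)[C@H](C)CC)[C@H]1O | intermediate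
24 | (2S)-2-(acetyloxy)propanoyl chloride | C[C@H](OC(C)=O)C(=O)Cl | starting material
25 | methylmagnesium bromide | C[Mg]Br | starting material
26 | (2S)-3-oxobutan-2-yl acetate | C[C@H](OC(C)=O)C(C)=O | intermediate
27 | tert-butyl (triphenylphosphoranylidene)acetate | CC(C)(C)OC(=O)C=P(c1ccccc1)(c1ccccc1)c1ccccc1 | starting material
28 | tert-butyl (2E,4S)-4-(acetyloxy)-3-methylpent-2-enoate | CC(C)(C)OC(=O)/C=C(\C)[C@H](C)OC(C)=O | intermediate
29 | (2E,4S)-4-(acetyloxy)-3-methylpent-2-enoic acid | OC(=O)/C=C(\C)[C@H](C)OC(C)=O | intermediate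
30 | (2E,4S)-4-(acetyloxy)-3-methylpent-2-enoic 2,4,6-trichlorobenzoic anhydride | O=C(OC(=O)/C=C(\C)[C@H](C)OC(C)=O)c1c(Cl)cc(Cl)cc1Cl | intermediate
31 | (1S,3aR,5S,6R,7S,7aR)-1-[(1S)-1-(acetyloxy)ethyl]-4-methylidene-6-{[(2R)-2-methylbutanoyl]oxy}-7-[(2S)-2-methyloxiran-2-yl]-2-oxooctahydro-1H-inden-5-yl (2E,4S)-4-(acetyloxy)-3-methylpent-2-enoate | C=C1[C@@H]2CC(=O)[C@H]([C@H](C)OC(C)=O)[C@H]2[C@H]([C@@]2(C)CO2)[C@@H](OC(=O)[C@H](C)CC)[C@H]1OC(=O)/C=C(\C)[C@H](C)OC(C)=O | target

**Step count and risks**

Total steps: 15. Longest linear sequence: 12 (steps 1–11 and 15); the acid side chain takes steps 12–14.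

Most likely to fail:

Step 8 (the proposed new ring closure). Risks are deprotonation of the radical cation at the ring methine instead of a methyl group, and slow capture by chromium against isomerisation of the β,γ-unsaturated aldehyde. The fallback sets out from 16 and uses the known thermal Lewis-acid carbonyl-ene cyclisation (ZnBr2, CH2Cl2, 0 °C), the same all-equatorial chair closure that turns citronellal into isopulegol; it gives 17 directly and rejoins the route at 17; no new compound is made (F0).

Step 9 (facial selectivity of the directed epoxidation). The (S) outcome rests on a transition-state model, not on a close precedent, and may be eroded by the substituent on C7a. The fallback sets out from 17 and replaces metal-directed oxygen transfer by a carbonate-tethered iodocyclisation. Boc2O/DMAP gives the tert-butyl carbonate F1. IBr (PhMe, −80 °C) closes the six-membered cyclic iodocarbonate F2 with the CH2I group equatorial. K2CO3 in MeOH at −20 °C then opens the carbonate and closes the epoxide from the same oxygen, which returns to the route at 19.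

Step 11 (allylic hydroxylation). Abstraction of the ring-fusion H-3a, over-oxidation to the enone, or acid opening of the epoxide could compete. The fallback sets out from 22 and does the oxidation stepwise with separable intermediates. PhSeCl (CH2Cl2, −78 °C) adds across the methylidene to give the chloro selenide F3. Warming with 2,6-lutidine removes HCl to give the allyl phenyl selenide F4 with a ring C4=C5 alkene. H2O2/pyridine then forms the selenoxide, whose [2,3]-sigmatropic shift restores the methylidene and delivers the axial C5–OH, rejoining the route at 23.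

**Further compounds**

F0 | step 8 | none | none
F1 | step 9 | tert-butyl (1S,3aR,6S,7R,7aR)-1-[(1S)-1-(acetyloxy)ethyl]-4-methylidene-2-oxo-7-(prop-1-en-2-yl)octahydro-1H-inden-6-yl carbonate | C=C1[C@@H]2CC(=O)[C@H]([C@H](C)OC(C)=O)[C@H]2[C@H](C(C)=C)[C@@H](OC(=O)OC(C)(C)C)C1
F2 | step 9 | cyclic iodocarbonate: six-membered carbonate bridging O-6 and the former isopropenyl carbon (now bearing CH3 and CH2I) of 17 | C=C1[C@@H]2CC(=O)[C@H]([C@H](C)OC(C)=O)[C@H]2[C@H]([C@@]3(C)CI)[C@@H](OC(=O)O3)C1
F3 | step 11 | chloro selenide: 22 with Cl on C4 and CH2SePh in place of the methylidene (C4 epimers) | c1ccccc1[Se]CC1(Cl)[C@@H]2CC(=O)[C@H]([C@H](C)OC(C)=O)[C@H]2[C@H]([C@@]2(C)CO2)[C@@H](OC(=O)[C@H](C)CC)C1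
F4 | step 11 | allyl phenyl selenide: 4-[(phenylselanyl)methyl] C4=C5 alkene isomer of 22 | c1ccccc1[Se]CC=1[C@@H]2CC(=O)[C@H]([C@H](C)OC(C)=O)[C@H]2[C@H]([C@@]2(C)CO2)[C@@H](OC(=O)[C@H](C)CC)C=1
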